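# Amaurone B: proposed total synthesis through silver-promoted ring expansion of a dibromobicyclo[3.1.0]hexane

**Conventions.** Ring atoms: C1 (CH bearing the triene), C2 (CHMe), C3 (C(Me)OH), C4 (CHOAc), C5 (C(Me)OH), C6 (CHOAc). The chain is C7 (on C1) to C12 (on the pyrone). The β face carries the four ring oxygens; the α face carries the C1 chain and the C2 methyl. TBDPS = tert-butyldiphenylsilyl.

Remark: the primary oxygen is carried as a TBDPS ether. Compound 20 is drawn as the cyclopropane isomer expected from carbene attack on the β face; the α-face isomer would give the same 21, because the cyclopropane carbons become a planar cation in step 13.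

## Analysis of the target

Amaurone B (42) joins C6 of a 2-methoxy-3,5-dimethyl-4-pyranone through an all-E, twice methyl-branched triene to C1 of a cyclohexane in which every ring carbon is a stereocentre. In the numbering above the ring is (1R,2S,3R,4R,5S,6S). The tertiary hydroxyls at C3 and C5 and the acetates at C4 and C6 all lie on the β face; the chain at C1 and the methyls at C2, C3 and C5 lie on the α face. The sensitive groups are the secondary acetates next to free tertiary hydroxyls (base, acyl shifts) and the C6 oxygen, which is β to C1 and is lost by elimination once C1 carries a carbonyl. The methoxypyrone–triene is sensitive to light, acid and nucleophiles. The difficulty is six contiguous stereocentres, two of them fully substituted carbinols in a 1,3 relationship, with no unfunctionalised ring carbon. The strategy rests on C5: it is a methyl-bearing carbon flanked by the oxygenated C4 and C6. C5 can therefore enter as a dihalocarbene carbon across a C4=C6 bond of a cyclopentene that already holds C1–C3. The oxygen on C3, next to C4, can then deliver the C4 oxygen through a carbonate tether when the three-membered ring opens.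

## Retrosynthetic reasoning

**C11=C12.** 42 is cut at the pyrone-side trisubstituted alkene into dienal 34 and pyrone phosphonate 41. This is the most convergent cut, and it lets the acetates be in place beforehand, so nothing is done to the pyrone–triene after it is formed. The forward olefination has to give the E alkene and leave two acetates and two tertiary hydroxyls alone.

**C9=C10, C7=C8 and the acetates.** 34 is traced through tetraol 33 to bis-acetonide dienal 32. 32 is cut twice at the chain alkenes, to enal 30 (with ylide 31) and to aldehyde 28 (with ylide 29). The acetates cannot be present at the stage of 28, since a C6 acetate β to the aldehyde would be expelled. The C3/C4 and C5/C6 diols are therefore masked as acetonides (26) and unmasked on the dienal, before the pyrone arrives.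

**C5–O and C6–O.** 26 comes from tetraol 25, and 25 from alkene 23 by cutting both C–O bonds at once. The forward syn-dihydroxylation must occur on the β face. The free C4 hydroxyl can direct an osmium–diamine reagent there by hydrogen bonding, and the C1 substituent shields the α face.

**C5–CH3.** 23 is cut at the C5 methyl to vinyl bromide 22, a cross-coupling on an sp2 carbon that cannot affect stereochemistry. 22 is the methanolysis product of cyclic carbonate 21. The carbonate is opened first, so that zerovalent palladium is offered a vinyl bromide but no ionisable allylic carbonate.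

**C4–O and the six-membered ring (key).** 21 is traced to dibromobicyclo[3.1.0]hexane 20 by removing the C4–O bond and restoring the C4–C6 bond. The forward step expands the ring, places the C4 oxygen cis to the C3 oxygen, and leaves bromine on C5. No other cut delivers the carbocycle, a stereocentre and the handle for the C5 methyl in one operation.

**C5 as a carbene carbon.** 20 is cut into cyclopentenyl carbonate 18 and the carbene from 19. 18 is the tert-butyl carbonate of cyclopentenol 17.

**C4=C6.** 17 is opened at its only alkene to diene 16 (ring-closing metathesis forward). 16 is the silyl ether of diol 15, the reduction product of lactone 14. The lactone is kept until this point because it fixes C1 relative to C2.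

**C1–C6.** 14 is cut at the α-vinyl group to lactone 8 and aldehyde 12, a vinyl cation equivalent. The forward enolate reaction must occur anti to the C2 methyl. 8 comes from hydroxymethyl lactone 6 through aldehyde 7.

**C1–C2.** 6 is cut between the lactone α-CH2 and C2 into epoxy alcohol 2 and acetonitrile 3. Backside opening of the epoxide at its secondary carbon sets C2 relative to C3. 2 is the asymmetric epoxidation product of 1, the source of absolute configuration.

**Pyrone.** 41 is cut at C–P to ethylpyrone 39. 39 is the O-methylation product of hydroxypyranone 38, the cyclisation product of diketo ester 37. 37 is cut at C4–C5 into keto ester 35 and amide 36.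

## Alternatives that were turned down

**Alternative 1:** Both C3–O and C6–O would be cut at once, back to the cis-disubstituted cyclohexa-1,3-diene A1. Forward, singlet oxygen adds across C3 and C6 on the face away from the C1 and C2 substituents to give endoperoxide A2. O–O reduction and dihydroxylation of C4=C5 would then complete the tetraol.
- For it: two oxygens enter in one reagent-free photochemical step with a built-in 1,4-cis relationship, and the path from A1 to a tetraol is shorter than the chosen one. On oxidation economy this alternative is stronger.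
- Against it: A1 is a 1,3-dimethyl diene with allylic hydrogens on both methyls and on both sp3 carbons, so the ene pathway competes with [4+2]. A1 can isomerise by hydrogen shifts. A2 carries a secondary bridgehead hydrogen at C6 and can rearrange to a hydroxy enone under base. The enantioselective synthesis of A1, with its cis C1/C2 pair, is left unsolved and would carry most of the steps.
- In its place the chosen route offers absolute configuration from a catalytic epoxidation, a C3/C4 pair that emerges differentiated from C5/C6, and a bromine handle for the C5 methyl.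

**Alternative 2:** C1–C6 and C2–C3 would be cut, leading to menthyloxybutenolide A3 and silyloxydiene A4. Forward, the Diels–Alder reaction on the face opposite the menthyloxy group, with acid work-up, gives the cis-fused cyclohexenone lactone A5.
- For it: the carbocycle and the cis C1–C2 pair arise in one convergent step from simple components with auxiliary control. On ring construction this alternative is stronger than the chosen route.
- Against it: in A5 the substituent on C2 is an acetal carbon that must be reduced all the way to a methyl group. C3 is still a CH(Me) that needs a late hydroxylation through an enolate. The C4 ketone, the C5=C6 alkene and the C3 carbinol must all be set by substrate control on the bicycle. The step count after the cycloaddition would exceed what is saved before it.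
- In its place the chosen route brings C2 and C3 in at their final oxidation levels and fixes C4 by a tether, not by facial bias.

**Alternative 3:** C4–O and C5–O would be cut from the C4=C5 alkene of cyclohexenediol A6. Forward, OsO4–TMEDA, hydrogen-bonded to the C3 and C6 hydroxyls, adds on their face to give the all-cis tetraol A7.
- For it: two allylic hydroxyls on the same face direct in concert, and A7 is the complete oxygenated core. On the last two C–O bonds this is as strong as the chosen route, which uses the same kind of directed osmylation on 23.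
- Against it: the step closes no ring and says nothing about how A6, with its tertiary carbinol, cis-1,4-diol and trisubstituted alkene, is assembled. The C4=C5 alkene of A6 lies between two oxygen-bearing carbons and is more hindered and electron-poorer than C5=C6 of 23.
- In its place the chosen route answers the ring and the C3/C4 oxygens in one step and keeps the directed osmylation as a late, low-risk operation.

Key step: step 13

## Route

Step 1
Reactants: 1 (E)-2-methylbut-2-en-1-ol
Product: 2 [(2S,3S)-2,3-dimethyloxiran-2-yl]methanol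
Conditions: Ti(OiPr)4 (cat.), L-(+)-diisopropyl tartrate (cat.), t-BuOOH, 4 Å molecular sieves, CH2Cl2, −20 °C
Reagents that add atoms: tert-butyl hydroperoxide, CC(C)(C)OO
Why: Sharpless asymmetric epoxidation of an (E)-trisubstituted allylic alcohol; the L-(+)-tartrate complex delivers oxygen to the face that gives the (2S,3S)-epoxide, which sets C3 and, after inversion in step 2, C2 of the target.

Step 2
Reactants: 2 [(2S,3S)-2,3-dimethyloxiran-2-yl]methanol; 3 acetonitrile
Product: 6 (4S,5R)-5-(hydroxymethyl)-4,5-dimethyloxolan-2-one, via dihydroxynitrile 4 (not isolated), via cyclic imidate 5 (not isolated)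
Conditions: 3 (3.5 equiv), n-BuLi (3.3 equiv), THF, −78 °C; 2, −78 → 25 °C; then 2 M HCl (aq), 25 → 40 °C
Reagents that add atoms: water, O
Why: The small lithiated nitrile opens the epoxide by SN2 attack at the secondary carbon with inversion (the fully substituted carbon is not attacked), which places the C2 methyl cis to the CH2OH carbon; on acidification the tertiary hydroxyl closes onto the nitrile and the five-membered imidate is hydrolysed to the γ-lactone.

Step 3
Reactants: 6 (4S,5R)-5-(hydroxymethyl)-4,5-dimethyloxolan-2-one
Product: 7 (2R,3S)-2,3-dimethyl-5-oxooxolane-2-carbaldehyde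
Conditions: Dess–Martin periodinane, CH2Cl2, 0 → 25 °C
Reagents that add atoms: none
Why: Dess–Martin oxidation of the primary alcohol; the aldehyde has a fully substituted α-carbon and cannot epimerise.

Step 4
Reactants: 7 (2R,3S)-2,3-dimethyl-5-oxooxolane-2-carbaldehyde
Product: 8 (4S,5S)-5-ethenyl-4,5-dimethyloxolan-2-one
Conditions: Ph3PCH3Br, KOtBu, THF, 0 °C; then 7, −78 → 0 °C
Reagents that add atoms: methyltriphenylphosphonium bromide, C[P+](c1ccccc1)(c1ccccc1)c1ccccc1.[Br-]
Why: Wittig methylenation; the aldehyde reacts far faster than the lactone carbonyl, and the new vinyl carbon is the future C4.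

Step 5
Reactants: 9 ethyl vinyl ether; 10 benzeneselenenyl chloride
Product: 12 2-(phenylselanyl)acetaldehyde, via chloro ether 11 (not isolated)
Conditions: CH2Cl2, −78 °C; then H2O, NaHCO3, 0 → 25 °C
Reagents that add atoms: water, O
Why: Electrophilic selenenylation of the enol ether puts selenium on the terminal carbon and chloride on the oxygen-bearing carbon; hydrolysis of the α-chloro ether releases the aldehyde, which is used fresh.

Step 6
Reactants: 8 (4S,5S)-5-ethenyl-4,5-dimethyloxolan-2-one; 12 2-(phenylselanyl)acetaldehyde
Product: 13 (3R,4S,5S)-5-ethenyl-3-[1-hydroxy-2-(phenylselanyl)ethyl]-4,5-dimethyloxolan-2-one (both carbinol epimers)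
Conditions: LiN(iPr)2, THF, −78 °C; 12, −78 °C; AcOH quench
Reagents that add atoms: none
Why: Aldol addition of the lactone lithium enolate; the aldehyde approaches anti to the adjacent ring methyl, which sets C1 of the target trans to the C2 methyl on the lactone; the carbinol centre is uncontrolled and disappears in step 7.

Step 7
Reactants: 13 (3R,4S,5S)-5-ethenyl-3-[1-hydroxy-2-(phenylselanyl)ethyl]-4,5-dimethyloxolan-2-one
Product: 14 (3S,4S,5S)-3,5-diethenyl-4,5-dimethyloxolan-2-one
Conditions: MsCl, Et3N, CH2Cl2, 0 → 25 °C
Reagents that add atoms: none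
Why: O-sulfonylation triggers selenium-assisted elimination of the β-hydroxy selenide through a seleniranium ion, an established vinylation of ester and lactone enolates; it gives the terminal vinyl group (future C6) without touching the α-centre, and the mild amine base leaves the alkene out of conjugation.

Step 8
Reactants: 14 (3S,4S,5S)-3,5-diethenyl-4,5-dimethyloxolan-2-one
Product: 15 (2S,3S,4S)-2-ethenyl-3,4-dimethylhex-5-ene-1,4-diol
Conditions: LiAlH4, Et2O, 0 °C
Reagents that add atoms: none
Why: Hydride reduction of the lactone frees the C3 tertiary hydroxyl and turns the carbonyl carbon into the C7 primary alcohol; carbonyl addition is faster than any enolisation of the α-vinyl centre.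

Step 9
Reactants: 15 (2S,3S,4S)-2-ethenyl-3,4-dimethylhex-5-ene-1,4-diol
Product: 16 (3S,4S,5S)-5-[(tert-butyldiphenylsilyloxy)methyl]-3,4-dimethylhepta-1,6-dien-3-ol
Conditions: TBDPSCl, imidazole, CH2Cl2, 0 → 25 °C
Reagents that add atoms: tert-butyl(chloro)diphenylsilane, CC(C)(C)[Si](Cl)(c1ccccc1)c1ccccc1
Why: Silylation of the primary hydroxyl only; the tertiary allylic hydroxyl is too hindered to react.

Step 10
Reactants: 16 (3S,4S,5S)-5-[(tert-butyldiphenylsilyloxy)methyl]-3,4-dimethylhepta-1,6-dien-3-ol
Product: 17 (1S,4S,5S)-4-[(tert-butyldiphenylsilyloxy)methyl]-1,5-dimethylcyclopent-2-en-1-ol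
Conditions: second-generation Grubbs catalyst (3 mol%), CH2Cl2, 40 °C
Reagents that add atoms: none
Why: Ring-closing metathesis of a 1,6-diene to a cyclopentene with loss of ethene; it forms the C4=C6 bond and tolerates the free tertiary allylic alcohol.

Step 11
Reactants: 17 (1S,4S,5S)-4-[(tert-butyldiphenylsilyloxy)methyl]-1,5-dimethylcyclopent-2-en-1-ol
Product: 18 tert-butyl (1S,4S,5S)-4-[(tert-butyldiphenylsilyloxy)methyl]-1,5-dimethylcyclopent-2-en-1-yl carbonate
Conditions: LiN(SiMe3)2, THF, −78 °C; Boc2O, −78 → 0 °C
Reagents that add atoms: di-tert-butyl dicarbonate, CC(C)(C)OC(=O)OC(=O)OC(C)(C)C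
Why: Acylation of the lithium tertiary alkoxide, the standard way to carbonates of hindered alcohols; it installs the oxygen tether for step 13 and masks the hydroxyl against the carbene.

Step 12
Reactants: 18 tert-butyl (1S,4S,5S)-4-[(tert-butyldiphenylsilyloxy)methyl]-1,5-dimethylcyclopent-2-en-1-yl carbonate; 19 bromoform
Product: 20 tert-butyl 6,6-dibromo-4-[(tert-butyldiphenylsilyloxy)methyl]-2,3-dimethylbicyclo[3.1.0]hexan-2-yl carbonate (bicyclic C2, C3, C4 = target C3, C2, C1; cyclopropane cis to the carbonate oxygen)
Conditions: 19 (excess), NaOH (50% aq), BnEt3NCl (cat.), CH2Cl2, 0 → 25 °C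
Reagents that add atoms: none
Why: Stereospecific [2+1] addition of dibromocarbene made by α-elimination under phase transfer; the carbene should approach the β face, away from the C1 silyloxymethyl and the α methyls, but this face choice is not carried into 21.

Step 13
Reactants: 20 tert-butyl 6,6-dibromo-4-[(tert-butyldiphenylsilyloxy)methyl]-2,3-dimethylbicyclo[3.1.0]hexan-2-yl carbonate
Product: 21 5-bromo-1α-[(tert-butyldiphenylsilyloxy)methyl]-2α,3α-dimethylcyclohex-5-ene-3β,4β-diyl carbonate (cis-fused 1,3-dioxolan-2-one, target numbering)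
Conditions: AgBF4 (2 equiv), 2,6-di-tert-butyl-4-methylpyridine (2.5 equiv), CH2Cl2, 0 → 25 °C, dark
Reagents that add atoms: none
Why: Monovalent silver removes the bromide that lies over the five-membered ring while the C4–C6 fusion bond opens in the orbital-symmetry-allowed disrotatory two-electron sense; only this bromide lets the ring carbons turn inward to a ring-compatible allyl cation, and the release of cyclopropane strain drives the ionisation. The six-membered carbocycle thus arises by ring expansion, through cleavage of the bond shared by the three- and five-membered rings, as a 2-bromocyclohexenyl cation spanning C4–C5–C6. The carbonyl oxygen of the C3 carbonate then adds to C4 in a 5-exo-trig closure, and the alkoxydioxolanylium ion sheds its tert-butyl group as isobutene and a proton, which the hindered pyridine takes up so that no acid reaches the silyl ether. The closest known reaction type is the silver-promoted electrocyclic opening of ring-fused gem-dibromocyclopropanes with capture of the cation by a tethered carbamate or carboxylate oxygen; a carbonate is a close analogue, and tert-butyl carbonates are established internal oxygen nucleophiles towards cationic carbon. The one new stereocentre, C4, is controlled by the tether: the O–C(=O)–O bridge from C3 reaches only the β face of C4, so the dioxolanone is cis-fused, and the configuration of the former cyclopropane carbons is erased in the planar cation. The step needs regioselective capture at C4 and not at C6; the tether secures this, since attack at C6 would need a bridged seven-membered ring, and tetrafluoroborate offers no external nucleophile. The bromine left on C5 is the handle for the methyl group.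

Step 14
Reactants: 21 5-bromo-1α-[(tert-butyldiphenylsilyloxy)methyl]-2α,3α-dimethylcyclohex-5-ene-3β,4β-diyl carbonate
Product: 22 5-bromo-1α-[(tert-butyldiphenylsilyloxy)methyl]-2α,3α-dimethylcyclohex-5-ene-3β,4β-diol
Conditions: K2CO3 (0.2 equiv), MeOH, 25 °C
Reagents that add atoms: none
Why: Base-catalysed methanolysis of the five-membered carbonate frees the C3/C4 diol; it is done before the coupling so that zerovalent palladium meets no allylic carbonate, and the vinyl bromide and silyl ether are inert.

Step 15
Reactants: 22 5-bromo-1α-[(tert-butyldiphenylsilyloxy)methyl]-2α,3α-dimethylcyclohex-5-ene-3β,4β-diol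
Product: 23 1α-[(tert-butyldiphenylsilyloxy)methyl]-2α,3α,5-trimethylcyclohex-5-ene-3β,4β-diol
Conditions: Me2Zn (4 equiv), Pd(PPh3)4 (5 mol%), THF, 65 °C
Reagents that add atoms: dimethylzinc, C[Zn]C
Why: Negishi coupling of the vinyl bromide installs the C5 methyl without moving the alkene; the excess reagent covers the two hydroxyl protons.

Step 16
Reactants: 23 1α-[(tert-butyldiphenylsilyloxy)methyl]-2α,3α,5-trimethylcyclohex-5-ene-3β,4β-diol
Product: 25 1α-[(tert-butyldiphenylsilyloxy)methyl]-2α,3α,5α-trimethylcyclohexane-3β,4β,5β,6β-tetraol, via osmate ester 24 (not isolated)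
Conditions: OsO4 (1.05 equiv), TMEDA (1.1 equiv), CH2Cl2, −78 °C; then Na2SO3 (aq), THF, 60 °C
Reagents that add atoms: osmium tetroxide, O=[Os](=O)(=O)=O
Why: Hydrogen-bond-directed syn-dihydroxylation; the diamine-bound oxidant is held by the allylic C4 hydroxyl (and the C3 hydroxyl) and adds to C5=C6 on the β face, which is also the face anti to the C1 substituent, so C5 and C6 are set all-cis to C3 and C4.

Step 17
Reactants: 25 1α-[(tert-butyldiphenylsilyloxy)methyl]-2α,3α,5α-trimethylcyclohexane-3β,4β,5β,6β-tetraol
Product: 26 3,4:5,6-bis-O-isopropylidene derivative of 25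
Conditions: Me2C(OMe)2, TsOH·H2O (cat.), acetone, 25 °C
Reagents that add atoms: 2,2-dimethoxypropane, COC(C)(C)OC
Why: Acid-catalysed acetal exchange; only the cis-1,2 pairs C3/C4 and C5/C6 can close dioxolanes, so one bis-acetonide is expected, and it turns the C6 oxygen into a poor leaving group before C1 carries an aldehyde.

Step 18
Reactants: 26 3,4:5,6-bis-O-isopropylidene derivative of 25
Product: 27 primary alcohol (C7–OH) of the bis-acetonide
Conditions: TBAF, THF, 25 °C
Reagents that add atoms: none
Why: Fluoride cleavage of the silyl ether; the acetonides are inert.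

Step 19
Reactants: 27 primary alcohol (C7–OH) of the bis-acetonide
Product: 28 C7 aldehyde of the bis-acetonide
Conditions: Dess–Martin periodinane, CH2Cl2, 0 → 25 °C
Reagents that add atoms: none
Why: Dess–Martin oxidation under non-basic conditions, which should preserve the C1 centre next to the new aldehyde.

Step 20
Reactants: 28 C7 aldehyde of the bis-acetonide; 29 2-(triphenylphosphoranylidene)propanal
Product: 30 (E)-2-methylprop-2-enal carrying the bis-acetonide ring at C3 (C7=C8 enal)
Conditions: 29 (1.5 equiv), toluene, 100 °C
Reagents that add atoms: none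
Why: Wittig reaction of a stabilised ylide gives the E trisubstituted enal (ring trans to the formyl group); the weakly basic ylide should neither epimerise C1 nor expel the acetal oxygen at C6.

Step 21
Reactants: 30 (E)-2-methylprop-2-enal carrying the bis-acetonide ring at C3; 31 (triphenylphosphoranylidene)acetaldehyde
Product: 32 (2E,4E)-4-methylpenta-2,4-dienal carrying the bis-acetonide ring at C5 (C7=C8, C9=C10)
Conditions: 31 (1.3 equiv), toluene, 80 °C
Reagents that add atoms: none
Why: Wittig two-carbon homologation with a formyl-stabilised ylide gives the E disubstituted alkene; the product dienal is less electrophilic than 30, which limits a second homologation.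

Step 22
Reactants: 32 (2E,4E)-4-methylpenta-2,4-dienal carrying the bis-acetonide ring at C5
Product: 33 (2E,4E)-4-methyl-5-[(1R,2S,3R,4R,5S,6S)-3,4,5,6-tetrahydroxy-2,3,5-trimethylcyclohexyl]penta-2,4-dienal (target numbering)
Conditions: CF3CO2H–H2O–THF, 0 → 25 °C
Reagents that add atoms: none
Why: Aqueous acid hydrolysis of both dioxolanes; the dienal carries no acid-labile group, and the E geometry prevents any ring hydroxyl from adding to the chain.

Step 23
Reactants: 33 (2E,4E)-4-methyl-5-[(1R,2S,3R,4R,5S,6S)-3,4,5,6-tetrahydroxy-2,3,5-trimethylcyclohexyl]penta-2,4-dienal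
Product: 34 4,6-di-O-acetate of 33
Conditions: Ac2O, pyridine, DMAP (cat.), CH2Cl2, 0 → 25 °C
Reagents that add atoms: acetic anhydride, CC(=O)OC(C)=O
Why: Acylation of the two secondary hydroxyls; the tertiary hydroxyls at C3 and C5 do not acylate under these mild conditions, and the aldehyde is now remote from C6.

Step 24
Reactants: 35 ethyl 2-methyl-3-oxopentanoate; 36 N-methoxy-N-methylpropanamide
Product: 37 ethyl 2,4-dimethyl-3,5-dioxoheptanoate (stereoisomers and tautomers)
Conditions: NaH, THF, 0 °C; n-BuLi, 0 °C; 36, −78 → 0 °C; HCl (aq)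
Reagents that add atoms: none
Why: Claisen-type acylation of the β-keto ester dianion at its γ-carbon; the Weinreb amide gives a stable tetrahedral adduct, so acylation stops at the mono stage.

Step 25
Reactants: 37 ethyl 2,4-dimethyl-3,5-dioxoheptanoate
Product: 38 6-ethyl-4-hydroxy-3,5-dimethyl-2H-pyran-2-one
Conditions: DBU, toluene, 110 °C; HCl (aq)
Reagents that add atoms: none
Why: Enol-oxygen lactonisation of the 3,5-diketo ester onto the ester carbonyl with loss of ethanol, the usual entry to 4-hydroxy-2-pyranones.

Step 26
Reactants: 38 6-ethyl-4-hydroxy-3,5-dimethyl-2H-pyran-2-one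
Product: 39 2-ethyl-6-methoxy-3,5-dimethyl-4H-pyran-4-one
Conditions: MeOTf, CH2Cl2, 25 °C; NaHCO3 (aq)
Reagents that add atoms: methyl trifluoromethanesulfonate, COS(=O)(=O)C(F)(F)F
Why: The hard methylating agent alkylates the neutral hydroxypyranone at the lactone carbonyl oxygen, and loss of the hydroxyl proton from the pyrylium salt gives the 2-methoxy-4-pyranone rather than the 4-methoxy-2-pyranone.

Step 27
Reactants: 39 2-ethyl-6-methoxy-3,5-dimethyl-4H-pyran-4-one
Product: 41 diethyl [1-(6-methoxy-3,5-dimethyl-4-oxo-4H-pyran-2-yl)ethyl]phosphonate (racemic), via phosphonite 40 (not isolated)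
Conditions: LiN(SiMe3)2, THF, −78 °C; ClP(OEt)2, −78 → 0 °C; then H2O2 (aq), 0 °C
Reagents that add atoms: diethyl chlorophosphite, CCOP(Cl)OCC; hydrogen peroxide, OO
Why: Lateral deprotonation of the ethyl CH2 (vinylogous to the pyranone carbonyl) and carbon-selective capture by the soft trivalent-phosphorus chloride, then oxidation to the phosphonate, as practised for ester and lactone enolates.

Step 28
Reactants: 34 4,6-di-O-acetate of 33; 41 diethyl [1-(6-methoxy-3,5-dimethyl-4-oxo-4H-pyran-2-yl)ethyl]phosphonate
Product: 42 Amaurone B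
Conditions: 41 (2 equiv), LiN(SiMe3)2 (1.9 equiv), THF, −78 °C; then 34, −78 → 0 °C, dark
Reagents that add atoms: none
Why: Horner–Wadsworth–Emmons olefination; the pyrone-stabilised α-methyl phosphonate anion adds 1,2 to the dienal and eliminates phosphate to give the E C11=C12 alkene (pyrone trans to the chain); the anion is too weak a base to disturb the acetates or deprotonate the tertiary hydroxyls.

## Compound list

1 | (E)-2-methylbut-2-en-1-ol (tiglyl alcohol) | C/C=C(\C)CO | starting material
2 | [(2S,3S)-2,3-dimethyloxiran-2-yl]methanol | C[C@@H]1O[C@@]1(C)CO | intermediate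
3 | acetonitrile | CC#N | starting material
4 | (3S,4R)-4,5-dihydroxy-3,4-dimethylpentanenitrile | N#CC[C@H](C)[C@@](C)(O)CO | intermediate (not isolated)
5 | [(2R,3S)-5-imino-2,3-dimethyloxolan-2-yl]methanol (cyclic imidate) | N=C1C[C@H](C)[C@](C)(CO)O1 | intermediate (not isolated)
6 | (4S,5R)-5-(hydroxymethyl)-4,5-dimethyloxolan-2-one | O=C1C[C@H](C)[C@](C)(CO)O1 | intermediate
7 | (2R,3S)-2,3-dimethyl-5-oxooxolane-2-carbaldehyde | O=C1C[C@H](C)[C@](C)(C=O)O1 | intermediate
8 | (4S,5S)-5-ethenyl-4,5-dimethyloxolan-2-one | O=C1C[C@H](C)[C@](C)(C=C)O1 | intermediate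
9 | ethyl vinyl ether | C=COCC | starting material
10 | benzeneselenenyl chloride | Cl[Se]c1ccccc1 | starting material
11 | 1-chloro-1-ethoxy-2-(phenylselanyl)ethane | CCOC(Cl)C[Se]c1ccccc1 | intermediate (not isolated)
12 | 2-(phenylselanyl)acetaldehyde | O=CC[Se]c1ccccc1 | intermediate
13 | (3R,4S,5S)-5-ethenyl-3-[1-hydroxy-2-(phenylselanyl)ethyl]-4,5-dimethyloxolan-2-one (carbinol epimers) | O=C1[C@@H](C(O)C[Se]c2ccccc2)[C@H](C)[C@](C)(C=C)O1 | intermediate
14 | (3S,4S,5S)-3,5-diethenyl-4,5-dimethyloxolan-2-one | O=C1[C@@H](C=C)[C@H](C)[C@](C)(C=C)O1 | intermediate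
15 | (2S,3S,4S)-2-ethenyl-3,4-dimethylhex-5-ene-1,4-diol | OC[C@@H](C=C)[C@H](C)[C@@](C)(O)C=C | intermediate
16 | (3S,4S,5S)-5-[(tert-butyldiphenylsilyloxy)methyl]-3,4-dimethylhepta-1,6-dien-3-ol | CC(C)(C)[Si](c1ccccc1)(c1ccccc1)OC[C@@H](C=C)[C@H](C)[C@@](C)(O)C=C | intermediate
17 | (1S,4S,5S)-4-[(tert-butyldiphenylsilyloxy)methyl]-1,5-dimethylcyclopent-2-en-1-ol | CC(C)(C)[Si](c1ccccc1)(c1ccccc1)OC[C@@H]1[C@H](C)[C@@](C)(O)C=C1 | intermediate
18 | tert-butyl (1S,4S,5S)-4-[(tert-butyldiphenylsilyloxy)methyl]-1,5-dimethylcyclopent-2-en-1-yl carbonate | CC(C)(C)[Si](c1ccccc1)(c1ccccc1)OC[C@@H]1[C@H](C)[C@@](C)(OC(=O)OC(C)(C)C)C=C1 | intermediate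
19 | bromoform | BrC(Br)Br | starting material
20 | tert-butyl 6,6-dibromo-4-[(tert-butyldiphenylsilyloxy)methyl]-2,3-dimethylbicyclo[3.1.0]hexan-2-yl carbonate (cyclopropane cis to the carbonate oxygen, trans to the 3-methyl and 4-silyloxymethyl groups) | CC(C)(C)[Si](c1ccccc1)(c1ccccc1)OC[C@@H]1[C@H](C)[C@@](C)(OC(=O)OC(C)(C)C)[C@@H]2[C@H]1C2(Br)Br | intermediate
21 | 5-bromo-1α-[(tert-butyldiphenylsilyloxy)methyl]-2α,3α-dimethylcyclohex-5-ene-3β,4β-diyl carbonate (cis-fused cyclic carbonate) | CC(C)(C)[Si](c1ccccc1)(c1ccccc1)OC[C@@H]1[C@H](C)[C@@]2(C)OC(=O)O[C@H]2C(Br)=C1 | intermediate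
22 | 5-bromo-1α-[(tert-butyldiphenylsilyloxy)methyl]-2α,3α-dimethylcyclohex-5-ene-3β,4β-diol | CC(C)(C)[Si](c1ccccc1)(c1ccccc1)OC[C@@H]1[C@H](C)[C@@](C)(O)[C@@H](O)C(Br)=C1 | intermediate
23 | 1α-[(tert-butyldiphenylsilyloxy)methyl]-2α,3α,5-trimethylcyclohex-5-ene-3β,4β-diol | CC(C)(C)[Si](c1ccccc1)(c1ccccc1)OC[C@@H]1[C@H](C)[C@@](C)(O)[C@@H](O)C(C)=C1 | intermediate
24 | cyclic C5,C6 osmate ester of 23 (hexavalent osmium, TMEDA bound) | CC(C)(C)[Si](c1ccccc1)(c1ccccc1)OC[C@@H]1[C@H](C)[C@@](C)(O)[C@@H](O)[C@@]2(C)O[Os](=O)(=O)O[C@@H]12.CN(C)CCN(C)C | intermediate (not isolated)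
25 | 1α-[(tert-butyldiphenylsilyloxy)methyl]-2α,3α,5α-trimethylcyclohexane-3β,4β,5β,6β-tetraol | CC(C)(C)[Si](c1ccccc1)(c1ccccc1)OC[C@@H]1[C@H](C)[C@@](C)(O)[C@@H](O)[C@@](C)(O)[C@H]1O | intermediate
26 | 3,4:5,6-bis-O-isopropylidene derivative of 25 | CC(C)(C)[Si](c1ccccc1)(c1ccccc1)OC[C@@H]1[C@H](C)[C@@]2(C)OC(C)(C)O[C@H]2[C@@]2(C)OC(C)(C)O[C@@H]12 | intermediate
27 | bis-acetonide primary alcohol (C7–OH) | OC[C@@H]1[C@H](C)[C@@]2(C)OC(C)(C)O[C@H]2[C@@]2(C)OC(C)(C)O[C@@H]12 | intermediate
28 | bis-acetonide C7 aldehyde | O=C[C@@H]1[C@H](C)[C@@]2(C)OC(C)(C)O[C@H]2[C@@]2(C)OC(C)(C)O[C@@H]12 | intermediate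
29 | 2-(triphenylphosphoranylidene)propanal | CC(C=O)=P(c1ccccc1)(c1ccccc1)c1ccccc1 | starting material
30 | (E)-2-methyl-3-(bis-acetonide ring)prop-2-enal | O=C/C(C)=C/[C@@H]1[C@H](C)[C@@]2(C)OC(C)(C)O[C@H]2[C@@]2(C)OC(C)(C)O[C@@H]12 | intermediate
31 | (triphenylphosphoranylidene)acetaldehyde | O=CC=P(c1ccccc1)(c1ccccc1)c1ccccc1 | starting material
32 | (2E,4E)-4-methyl-5-(bis-acetonide ring)penta-2,4-dienal | O=C/C=C/C(C)=C/[C@@H]1[C@H](C)[C@@]2(C)OC(C)(C)O[C@H]2[C@@]2(C)OC(C)(C)O[C@@H]12 | intermediate
33 | (2E,4E)-4-methyl-5-[(1R,2S,3R,4R,5S,6S)-3,4,5,6-tetrahydroxy-2,3,5-trimethylcyclohexyl]penta-2,4-dienal (target numbering) | O=C/C=C/C(C)=C/[C@@H]1[C@H](C)[C@@](C)(O)[C@@H](O)[C@@](C)(O)[C@H]1O | intermediate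
34 | 4,6-di-O-acetate of 33 | O=C/C=C/C(C)=C/[C@@H]1[C@H](C)[C@@](C)(O)[C@@H](OC(C)=O)[C@@](C)(O)[C@H]1OC(C)=O | intermediate
35 | ethyl 2-methyl-3-oxopentanoate | CCC(=O)C(C)C(=O)OCC | starting material
36 | N-methoxy-N-methylpropanamide | CCC(=O)N(C)OC | starting material
37 | ethyl 2,4-dimethyl-3,5-dioxoheptanoate | CCOC(=O)C(C)C(=O)C(C)C(=O)CC | intermediate
38 | 6-ethyl-4-hydroxy-3,5-dimethyl-2H-pyran-2-one | CCc1oc(=O)c(C)c(O)c1C | intermediate
39 | 2-ethyl-6-methoxy-3,5-dimethyl-4H-pyran-4-one | CCc1oc(OC)c(C)c(=O)c1C | intermediate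
40 | diethyl [1-(6-methoxy-3,5-dimethyl-4-oxo-4H-pyran-2-yl)ethyl]phosphonite | CCOP(OCC)C(C)c1oc(OC)c(C)c(=O)c1C | intermediate (not isolated)
41 | diethyl [1-(6-methoxy-3,5-dimethyl-4-oxo-4H-pyran-2-yl)ethyl]phosphonate | CCOP(=O)(OCC)C(C)c1oc(OC)c(C)c(=O)c1C | intermediate
42 | Amaurone B | COc1oc(/C(C)=C/C=C/C(C)=C/[C@@H]2[C@H](C)[C@@](C)(O)[C@@H](OC(C)=O)[C@@](C)(O)[C@H]2OC(C)=O)c(C)c(=O)c1C | target

## Step count and least certain steps

Total: 28 steps. Longest linear sequence: 23 steps (steps 1–4, 6–23 and 28). The pyrone branch (steps 24–27) and the reagent preparation (step 5) are side branches.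

**Step 13 (key).** The bromocyclohexenyl cation may lose a proton from C1 and give a bromodiene before the carbonate closes. Acid-induced loss of the tert-butyl carbonate ahead of ionisation, or desilylation if the acid is not fully scavenged, would also divert material. Fallback, from 17 back to 21: the alkoxide of 17 is acylated with dimethylcarbamoyl chloride to the N,N-dimethylcarbamate F1. Dibromocarbene addition gives the dibromocyclopropane carbamate F2. AgBF4 then opens F2 with capture by the carbamate carbonyl oxygen, a trap that cannot fragment before it has closed, to the dioxolan-2-iminium salt F3. Aqueous bicarbonate hydrolyses F3 to 21.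

**Step 12.** Cycloaddition to a hindered alkene that is inductively deactivated by the allylic carbonate may be slow, and the carbonate may be hydrolysed under the biphasic hydroxide conditions. Fallback, from 17 back to 20: the tertiary hydroxyl is silylated (Et3SiOTf, 2,6-lutidine) to the triethylsilyl ether F4, a less deactivating and base-stable group. Carbene addition gives the dibromocyclopropane silyl ether F5. Mild aqueous acetic acid removes the triethylsilyl group to the dibromocyclopropyl alcohol F6, and the carbonate is then installed as in step 11 to reach 20.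

**Step 2.** Opening at the secondary carbon next to a fully substituted centre may be slow. Migration of the epoxide towards C1 in the alkoxide (Payne-type) and self-condensation of the nitrile anion may then compete. Fallback, from 2 back to 6: 2 is silylated (TBSCl, imidazole) to the silyl ether F7. Allylmagnesium bromide with catalytic CuI opens F7 at the secondary carbon to the homoallylic tertiary alcohol F8. Ozonolysis (O3, then Me2S) gives the lactol F9, and oxidation (TEMPO, PhI(OAc)2) gives the silyloxymethyl lactone F10. HF in acetonitrile removes the silyl group to give 6.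

**Step 6 (with step 7).** Facial discrimination at the enolate carbon may be incomplete. Proton transfer from the enolisable selenoaldehyde and migration of the new alkene into conjugation during the elimination are the other risks. Fallback, from 8 back to 14: the enolate of 8 is added in conjugate fashion to phenyl vinyl sulfoxide to give the sulfinylethyl lactone F11. Thermal syn-elimination of the sulfoxide (toluene, 110 °C, CaCO3) then gives 14.

**Step 27.** The delocalised pyranone anion may be captured at oxygen, not at carbon, or phosphinylated twice. Fallback, from 39 and 32 to 42, replacing steps 22, 23, 27 and 28: lithiated 39 adds to dienal 32 in a vinylogous aldol reaction to give the hydroxy adduct F12. Sulfonylation and base-induced elimination (MsCl, Et3N, then DBU) give the protected triene F13. Aqueous trifluoroacetic acid removes the acetonides to the tetraol F14, and selective acetylation of the two secondary hydroxyls (Ac2O, pyridine, DMAP) gives 42.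

## Further compounds

F1 | step 13 | (1S,4S,5S)-4-[(tert-butyldiphenylsilyloxy)methyl]-1,5-dimethylcyclopent-2-en-1-yl N,N-dimethylcarbamate | CC(C)(C)[Si](c1ccccc1)(c1ccccc1)OC[C@@H]1[C@H](C)[C@@](C)(OC(=O)N(C)C)C=C1
F2 | step 13 | 6,6-dibromobicyclo[3.1.0]hexan-2-yl N,N-dimethylcarbamate analogue of 20 | CC(C)(C)[Si](c1ccccc1)(c1ccccc1)OC[C@@H]1[C@H](C)[C@@](C)(OC(=O)N(C)C)[C@@H]2[C@H]1C2(Br)Br
F3 | step 13 | cis-fused 2-(dimethyliminio)-1,3-dioxolane tetrafluoroborate corresponding to 21 | CC(C)(C)[Si](c1ccccc1)(c1ccccc1)OC[C@@H]1[C@H](C)[C@@]2(C)OC(=[N+](C)C)O[C@H]2C(Br)=C1.F[B-](F)(F)F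
F4 | step 12 | triethylsilyl ether of 17 | CC(C)(C)[Si](c1ccccc1)(c1ccccc1)OC[C@@H]1[C@H](C)[C@@](C)(O[Si](CC)(CC)CC)C=C1
F5 | step 12 | 6,6-dibromobicyclo[3.1.0]hexane triethylsilyl ether | CC(C)(C)[Si](c1ccccc1)(c1ccccc1)OC[C@@H]1[C@H](C)[C@@](C)(O[Si](CC)(CC)CC)[C@@H]2[C@H]1C2(Br)Br
F6 | step 12 | 6,6-dibromo-4-[(tert-butyldiphenylsilyloxy)methyl]-2,3-dimethylbicyclo[3.1.0]hexan-2-ol | CC(C)(C)[Si](c1ccccc1)(c1ccccc1)OC[C@@H]1[C@H](C)[C@@](C)(O)[C@@H]2[C@H]1C2(Br)Br
F7 | step 2 | tert-butyl{[(2S,3S)-2,3-dimethyloxiran-2-yl]methoxy}dimethylsilane | C[C@@H]1O[C@@]1(C)CO[Si](C)(C)C(C)(C)C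
F8 | step 2 | (2R,3S)-1-(tert-butyldimethylsilyloxy)-2,3-dimethylhex-5-en-2-ol | C=CC[C@H](C)[C@@](C)(O)CO[Si](C)(C)C(C)(C)C
F9 | step 2 | (4S,5R)-5-[(tert-butyldimethylsilyloxy)methyl]-4,5-dimethyloxolan-2-ol (anomers) | OC1C[C@H](C)[C@](C)(CO[Si](C)(C)C(C)(C)C)O1
F10 | step 2 | (4S,5R)-5-[(tert-butyldimethylsilyloxy)methyl]-4,5-dimethyloxolan-2-one | O=C1C[C@H](C)[C@](C)(CO[Si](C)(C)C(C)(C)C)O1
F11 | step 6 | (3S,4S,5S)-5-ethenyl-4,5-dimethyl-3-[2-(phenylsulfinyl)ethyl]oxolan-2-one | O=C1[C@@H](CCS(=O)c2ccccc2)[C@H](C)[C@](C)(C=C)O1
F12 | step 27 | C11-hydroxy aldol adduct of 39 and 32 (bis-acetonide, epimers at C11 and C12) | COc1oc(C(C)C(O)/C=C/C(C)=C/[C@@H]2[C@H](C)[C@@]3(C)OC(C)(C)O[C@H]3[C@@]3(C)OC(C)(C)O[C@@H]23)c(C)c(=O)c1C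
F13 | step 27 | bis-acetonide of the deacetylated target (all-E triene) | COc1oc(/C(C)=C/C=C/C(C)=C/[C@@H]2[C@H](C)[C@@]3(C)OC(C)(C)O[C@H]3[C@@]3(C)OC(C)(C)O[C@@H]23)c(C)c(=O)c1C
F14 | step 27 | 4,6-di-O-deacetyl Amaurone B (tetraol) | COc1oc(/C(C)=C/C=C/C(C)=C/[C@@H]2[C@H](C)[C@@](C)(O)[C@@H](O)[C@@](C)(O)[C@H]2O)c(C)c(=O)c1C
A1 | alternative 1 | tert-butyldimethylsilyl ether of cis-(2,4,6-trimethylcyclohexa-2,4-dien-1-yl)methanol | CC(C)(C)[Si](C)(C)OC[C@H]1C=C(C)C=C(C)[C@H]1C
A2 | alternative 1 | 2,3-dioxabicyclo[2.2.2]oct-5-ene endoperoxide from A1 | CC(C)(C)[Si](C)(C)OC[C@@H]1[C@H](C)[C@@]2(C)OO[C@@H]1C(C)=C2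
A3 | alternative 2 | 5-(menthyloxy)furan-2(5H)-one | O=C1O[C@@H](O[C@@H]2C[C@H](C)CC[C@H]2C(C)C)C=C1
A4 | alternative 2 | tert-butyldimethyl[(2-methylpenta-1,3-dien-3-yl)oxy]silane | C=C(C)C(O[Si](C)(C)C(C)(C)C)=CC
A5 | alternative 2 | cis-fused cyclohexenone lactone with the menthyloxy acetal | O=C1O[C@@H](O[C@@H]3C[C@H](C)CC[C@H]3C(C)C)[C@H]2[C@@H]1C=C(C)C(=O)[C@H]2C
A6 | alternative 3 | 1α-[(tert-butyldimethylsilyloxy)methyl]-2α,3α,5-trimethylcyclohex-4-ene-3β,6β-diol | CC(C)(C)[Si](C)(C)OC[C@@H]1[C@H](C)[C@@](C)(O)C=C(C)[C@H]1O
A7 | alternative 3 | all-cis cyclohexane-1,2,3,4-tetraol (tert-butyldimethylsilyl ether) | CC(C)(C)[Si](C)(C)OC[C@@H]1[C@H](C)[C@@](C)(O)[C@@H](O)[C@@](C)(O)[C@H]1O
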